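The route rests on one disconnection: the C3–C3a bond of the 2,3-dihydrobenzofuran, which is also a bond of the eight-membered carbocycle. The precursor is an all-trans 1,2,3-trisubstituted indane bearing a free resorcinol ring and, on the diarylmethine carbon, an intact (E)-4-hydroxystilbene arm. Two-electron oxidation dearomatizes the hydroxystilbene to a quinone methide cation; its electrophilic carbon, the future C3 and vinylogous para position of the 4-hydroxyphenyl ring on C2, is attacked by the future C3a, which lies ortho and para to the two resorcinol oxygens, and the adjacent phenol then closes the furan. One operation thus forms the carbocycle, the dihydrofuran and both furan stereocentres.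

Key step: step 13

Assumption: in step 2 (S)-BINAP is taken to deliver the (3S)-indanone; if the sense of induction is the opposite, (R)-BINAP is used and nothing else changes; boronate 2 and styrene 19 are taken as purchasable.

Indane locants used below: C1 is the carbon that ends up bearing the diarylmethyl group, C2 bears the resorcinol-type ring, C3 bears the 4-methoxyphenyl group, and the methoxy groups sit on C4 and C6.

Step 1
Reactants: 1 2-bromo-3,5-dimethoxybenzaldehyde; 2 1-(4-methoxyphenyl)vinylboronic acid pinacol ester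
Product: 3 3,5-dimethoxy-2-[1-(4-methoxyphenyl)ethenyl]benzaldehyde
Conditions: Pd(OAc)2, SPhos, K3PO4, toluene/H2O, 90 °C
Reagents that add atoms: none
Why: Suzuki–Miyaura coupling, in which the biaryl phosphine handles the doubly ortho-substituted bromide and the aldehyde is left untouched.

Step 2
Reactants: 3 3,5-dimethoxy-2-[1-(4-methoxyphenyl)ethenyl]benzaldehyde
Product: 4 (3S)-4,6-dimethoxy-3-(4-methoxyphenyl)indan-1-one
Conditions: [Rh((S)-BINAP)]ClO4 (5 mol %), CH2Cl2, 25 °C
Reagents that add atoms: none
Why: Rh-catalysed enantioselective intramolecular alkene hydroacylation, in which the acyl rhodium hydride adds across the 1,1-disubstituted alkene with the acyl carbon going to the CH2 terminus and the chiral BINAP pocket fixes C3 as S (sense as assumed above).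

Step 3
Reactants: 5 5-bromobenzene-1,3-diol
Product: 6 1-bromo-3,5-bis(triisopropylsilyloxy)benzene
Conditions: TIPSCl, imidazole, DMF, 25 °C
Reagents that add atoms: chlorotri(propan-2-yl)silane (TIPSCl), CC(C)[Si](Cl)(C(C)C)C(C)C
Why: Standard phenol silylation; the bulky silyl ethers should survive the base, acid and organometallic steps that follow and are orthogonal to methyl ethers.

Step 4
Reactants: 4 (3S)-indanone; 6 1-bromo-3,5-bis(triisopropylsilyloxy)benzene
Product: 7 (2S,3S)-2,3-trans-2-aryl-3-aryl-indan-1-one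
Conditions: Pd(OAc)2, XPhos, K3PO4, toluene, 90 °C; aq. NH4Cl
Reagents that add atoms: none
Why: Palladium-catalysed ketone α-arylation; the more acidic mono-arylated product rests as its enolate, which prevents diarylation, and its protonation gives the more stable 2,3-trans isomer, so C2 is set from C3 under thermodynamic control.

Step 5
Reactants: 7 trans-2,3-diarylindanone
Product: 8 (2S,3S)-1-methylidene-indane
Conditions: Cp2TiMe2, toluene, 75 °C, dark
Reagents that add atoms: dimethyltitanocene (Cp2TiMe2), C[Ti](C)(C1C=CC=C1)C1C=CC=C1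
Why: Petasis methylenation with the non-basic titanium methylidene, chosen because a phosphorus ylide would only enolize this acidic α-aryl ketone; no stereocentre is touched.

Step 6
Reactants: 8 1-methylidene-indane
Product: 10 1,2-cis indan-1-ylmethanol, via alkylborane 9 (not isolated)
Conditions: 9-BBN, THF, 25 → 60 °C; then aq. NaOH, H2O2, 0 °C
Reagents that add atoms: hydrogen peroxide, OO
Why: Anti-Markovnikov hydroboration–oxidation; boron adds to the CH2 terminus from the face opposite the C2 aryl group, which should give mainly the 1,2-cis alcohol, a centre that is corrected in step 7.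

Step 7
Reactants: 10 1,2-cis indan-1-ylmethanol
Product: 12 all-trans indane-1-carbaldehyde, via cis-aldehyde 11 (not isolated)
Conditions: Dess–Martin periodinane, NaHCO3, CH2Cl2, 0 → 25 °C; then DBU, 25 °C
Reagents that add atoms: none
Why: Dess–Martin oxidation followed by base-mediated epimerization of the benzylic α-formyl centre, which should settle C1 in the thermodynamically preferred 1,2-trans (all-trans) arrangement.

Step 8
Reactants: 13 1-bromo-3,5-dimethoxybenzene
Product: 14 1-bromo-2-iodo-3,5-dimethoxybenzene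
Conditions: NIS, TFA (cat.), MeCN, 25 °C
Reagents that add atoms: N-iodosuccinimide, O=C1CCC(=O)N1I
Why: Electrophilic aromatic iodination at the position para to one methoxy and ortho to the other, next to bromine, the usual site of attack in 3,5-dimethoxyaryl systems.

Step 9
Reactants: 14 1-bromo-2-iodo-3,5-dimethoxybenzene; 12 all-trans indane-1-carbaldehyde
Product: 16 (2-bromo-4,6-dimethoxyphenyl)(indan-1-yl)methanol as a mixture of carbinol epimers, via arylmagnesium chloride 15 (not isolated)
Conditions: i-PrMgCl·LiCl, THF, −40 °C; then 12, LaCl3·2LiCl, −40 → −20 °C; aq. NH4Cl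
Reagents that add atoms: none
Why: Iodine–magnesium exchange is selective for iodide over bromide and the ortho-bromoaryl Grignard reagent should resist aryne formation at low temperature; LaCl3·2LiCl favours 1,2-addition over enolization, and the carbinol configuration is irrelevant because this centre is ionized in step 10.

Step 10
Reactants: 16 diaryl carbinol; 17 anisole
Product: 18 (1R,2S,3S)-1-[(R)-(2-bromo-4,6-dimethoxyphenyl)(4-methoxyphenyl)methyl]indane
Conditions: TFA, anisole/CH2Cl2, −40 → 0 °C
Reagents that add atoms: none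
Why: SN1-type Friedel–Crafts alkylation of anisole at its para position by the benzylic cation stabilized by the ortho and para methoxy groups; the hydrogen on C1 of the indane eclipses the cation plane (allylic 1,3-strain) and anisole should approach over the flat benzo ring, anti to the substituted C2 (Felkin–Anh-type control), which gives the (R) diarylmethine centre.

Step 11
Reactants: 18 aryl bromide; 19 tert-butyldimethyl(4-vinylphenoxy)silane
Product: 20 tris-silylated (E)-stilbene
Conditions: Pd2(dba)3, [HP(t-Bu)3]BF4, Cy2NMe, dioxane, 100 °C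
Reagents that add atoms: none
Why: Mizoroki–Heck reaction; the electron-rich bulky phosphine activates the hindered aryl bromide, and syn insertion followed by β-hydride elimination gives the (E)-stilbene.

Step 12
Reactants: 20 tris-silylated (E)-stilbene
Product: 21 triphenol (free resorcinol ring and free 4-hydroxystilbene)
Conditions: TBAF, THF, 0 °C; aq. NH4Cl
Reagents that add atoms: none
Why: Fluoride-mediated desilylation removes all three silyl ethers while the six methyl ethers and the stilbene stay intact.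

Step 13
Reactants: 21 triphenol
Product: 23 hexamethyl ether of stenophyllol B, via quinone methide 22 (not isolated)
Conditions: PhI(OAc)2 (1.05 equiv), (CF3)2CHOH (2 mM), 0 → 25 °C
Reagents that add atoms: none
Why: Proposed new method: PhI(OAc)2 should oxidize the most electron-rich phenol, the 4-hydroxystilbene, by two electrons to a dearomatized quinone methide cation whose positive charge sits on the stilbene carbon next to the dimethoxyphenylene ring; the free resorcinol ring on C2 of the indane attacks this carbon through its ortho carbon (ortho to one OH, para to the other) to give quinone methide 22, and the phenol next to the new bond then adds to the quinone methide carbon, which rearomatizes that ring. The closest known reactions are the biomimetic oxidative 8–10′ coupling of 4-hydroxystilbenes to ε-viniferin-type dihydrobenzofurans and trivalent-iodine phenol dearomatization with arene capture in fluorinated alcohols; new is the intramolecular use on a non-conjugated resorcinol to close a medium ring. The eight-membered carbocycle closes by 8-exo Friedel–Crafts attack on the proximal stilbene carbon, the dihydrofuran by 5-exo-trig oxa-1,6-addition. The new stereocentre C3 of the furan is controlled by the diarylmethine centre: its C–H lies in the plane of the dimethoxyphenylene ring toward the ortho methoxy group (allylic 1,3-strain), the indane therefore sits on one face of that ring and delivers the resorcinol to the same face of the alkene, whose distal carbon points away from the methine; C2 of the furan then forms trans to C3, the more stable arrangement, reached reversibly through the quinone methide. The step needs chemoselective oxidation of the hydroxystilbene (all other phenols are methyl ethers and the resorcinol resists oxidation) and attack by the resorcinol carbon instead of C7 of the indane benzo ring, which would close a seven-membered ring; the higher nucleophilicity of the free resorcinol, high dilution and the cation-stabilizing solvent should secure this.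

Step 14
Reactants: 23 hexamethyl ether of stenophyllol B
Product: 24 stenophyllol B
Conditions: BBr3, CH2Cl2, −78 → 25 °C; then MeOH/H2O
Reagents that add atoms: none
Why: Lewis-acid demethylation of the six aryl methyl ethers; any reversible opening of the dihydrofuran at its benzylic C–O bond should reclose to the trans isomer, so no stereocentre is lost.

Compound list
1 | 2-bromo-3,5-dimethoxybenzaldehyde | COc1cc(OC)c(Br)c(C=O)c1 | starting material
2 | 2-[1-(4-methoxyphenyl)ethenyl]-4,4,5,5-tetramethyl-1,3,2-dioxaborolane | COc1ccc(C(=C)B2OC(C)(C)C(C)(C)O2)cc1 | starting material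
3 | 3,5-dimethoxy-2-[1-(4-methoxyphenyl)ethenyl]benzaldehyde | COc1ccc(C(=C)c2c(OC)cc(OC)cc2C=O)cc1 | intermediate
4 | (3S)-4,6-dimethoxy-3-(4-methoxyphenyl)-2,3-dihydro-1H-inden-1-one | COc1ccc([C@H]2c3c(OC)cc(OC)cc3C(=O)C2)cc1 | intermediate
5 | 5-bromobenzene-1,3-diol | Oc1cc(O)cc(Br)c1 | starting material
6 | 1-bromo-3,5-bis(triisopropylsilyloxy)benzene | CC(C)[Si](Oc1cc(Br)cc(O[Si](C(C)C)(C(C)C)C(C)C)c1)(C(C)C)C(C)C | intermediate
7 | (2S,3S)-2-[3,5-bis(triisopropylsilyloxy)phenyl]-4,6-dimethoxy-3-(4-methoxyphenyl)-2,3-dihydro-1H-inden-1-one (2,3-trans) | COc1ccc([C@H]2c3c(OC)cc(OC)cc3C(=O)[C@@H]2c2cc(O[Si](C(C)C)(C(C)C)C(C)C)cc(O[Si](C(C)C)(C(C)C)C(C)C)c2)cc1 | intermediate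
8 | (2S,3S)-2-[3,5-bis(triisopropylsilyloxy)phenyl]-4,6-dimethoxy-3-(4-methoxyphenyl)-1-methylideneindane | COc1ccc([C@H]2c3c(OC)cc(OC)cc3C(=C)[C@@H]2c2cc(O[Si](C(C)C)(C(C)C)C(C)C)cc(O[Si](C(C)C)(C(C)C)C(C)C)c2)cc1 | intermediate
9 | 9-{[(1R,2S,3S)-2-[3,5-bis(triisopropylsilyloxy)phenyl]-4,6-dimethoxy-3-(4-methoxyphenyl)indan-1-yl]methyl}-9-borabicyclo[3.3.1]nonane (1,2-cis) | COc1ccc([C@H]2c3c(OC)cc(OC)cc3[C@H](CB3C4CCCC3CCC4)[C@@H]2c2cc(O[Si](C(C)C)(C(C)C)C(C)C)cc(O[Si](C(C)C)(C(C)C)C(C)C)c2)cc1 | intermediate
10 | [(1R,2R,3S)-2-[3,5-bis(triisopropylsilyloxy)phenyl]-4,6-dimethoxy-3-(4-methoxyphenyl)indan-1-yl]methanol (1,2-cis, 2,3-trans) | COc1ccc([C@H]2c3c(OC)cc(OC)cc3[C@H](CO)[C@@H]2c2cc(O[Si](C(C)C)(C(C)C)C(C)C)cc(O[Si](C(C)C)(C(C)C)C(C)C)c2)cc1 | intermediate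
11 | (1R,2R,3S)-2-[3,5-bis(triisopropylsilyloxy)phenyl]-4,6-dimethoxy-3-(4-methoxyphenyl)indane-1-carbaldehyde (1,2-cis) | COc1ccc([C@H]2c3c(OC)cc(OC)cc3[C@H](C=O)[C@@H]2c2cc(O[Si](C(C)C)(C(C)C)C(C)C)cc(O[Si](C(C)C)(C(C)C)C(C)C)c2)cc1 | intermediate
12 | (1S,2R,3S)-2-[3,5-bis(triisopropylsilyloxy)phenyl]-4,6-dimethoxy-3-(4-methoxyphenyl)indane-1-carbaldehyde (all-trans) | COc1ccc([C@H]2c3c(OC)cc(OC)cc3[C@@H](C=O)[C@@H]2c2cc(O[Si](C(C)C)(C(C)C)C(C)C)cc(O[Si](C(C)C)(C(C)C)C(C)C)c2)cc1 | intermediate
13 | 1-bromo-3,5-dimethoxybenzene | COc1cc(Br)cc(OC)c1 | starting material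
14 | 1-bromo-2-iodo-3,5-dimethoxybenzene | COc1cc(Br)c(I)c(OC)c1 | intermediate
15 | (2-bromo-4,6-dimethoxyphenyl)magnesium chloride (LiCl complex) | COc1cc(Br)c([Mg]Cl)c(OC)c1 | intermediate
16 | (2-bromo-4,6-dimethoxyphenyl)[(1S,2R,3S)-2-[3,5-bis(triisopropylsilyloxy)phenyl]-4,6-dimethoxy-3-(4-methoxyphenyl)indan-1-yl]methanol (all-trans indane; carbinol centre a mixture) | COc1ccc([C@H]2c3c(OC)cc(OC)cc3[C@@H](C(O)c3c(OC)cc(OC)cc3Br)[C@@H]2c2cc(O[Si](C(C)C)(C(C)C)C(C)C)cc(O[Si](C(C)C)(C(C)C)C(C)C)c2)cc1 | intermediate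
17 | anisole | COc1ccccc1 | starting material
18 | (1R,2S,3S)-1-[(R)-(2-bromo-4,6-dimethoxyphenyl)(4-methoxyphenyl)methyl]-2-[3,5-bis(triisopropylsilyloxy)phenyl]-4,6-dimethoxy-3-(4-methoxyphenyl)indane | COc1ccc([C@H]2c3c(OC)cc(OC)cc3[C@@H]([C@H](c3ccc(OC)cc3)c3c(OC)cc(OC)cc3Br)[C@@H]2c2cc(O[Si](C(C)C)(C(C)C)C(C)C)cc(O[Si](C(C)C)(C(C)C)C(C)C)c2)cc1 | intermediate
19 | tert-butyldimethyl(4-vinylphenoxy)silane | C=Cc1ccc(O[Si](C)(C)C(C)(C)C)cc1 | starting material
20 | (1R,2S,3S)-1-[(R)-{2-[(E)-2-(4-tert-butyldimethylsilyloxyphenyl)ethenyl]-4,6-dimethoxyphenyl}(4-methoxyphenyl)methyl]-2-[3,5-bis(triisopropylsilyloxy)phenyl]-4,6-dimethoxy-3-(4-methoxyphenyl)indane | COc1ccc([C@H]2c3c(OC)cc(OC)cc3[C@@H]([C@H](c3ccc(OC)cc3)c3c(OC)cc(OC)cc3/C=C/c3ccc(O[Si](C)(C)C(C)(C)C)cc3)[C@@H]2c2cc(O[Si](C(C)C)(C(C)C)C(C)C)cc(O[Si](C(C)C)(C(C)C)C(C)C)c2)cc1 | intermediate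
21 | 5-[(1R,2S,3S)-1-[(R)-{2-[(E)-2-(4-hydroxyphenyl)ethenyl]-4,6-dimethoxyphenyl}(4-methoxyphenyl)methyl]-4,6-dimethoxy-3-(4-methoxyphenyl)indan-2-yl]benzene-1,3-diol | COc1ccc([C@H]2c3c(OC)cc(OC)cc3[C@@H]([C@H](c3ccc(OC)cc3)c3c(OC)cc(OC)cc3/C=C/c3ccc(O)cc3)[C@@H]2c2cc(O)cc(O)c2)cc1 | intermediate
22 | para-quinone methide formed after closure of the eight-membered ring (new aryl–carbon bond in place, resorcinol OH groups free, furan not yet closed; configuration as in 23) | COc1ccc([C@H]2c3c(OC)cc(OC)cc3[C@H]3[C@H](c4ccc(OC)cc4)c4c(OC)cc(OC)cc4[C@@H](C=C4C=CC(=O)C=C4)c4c(O)cc(O)cc4[C@H]23)cc1 | intermediate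
23 | hexa-O-methylstenophyllol B (OMe on both 4-oxyphenyl rings of the indane part and on both resorcinol rings outside the benzofuran; free OH at C6 of the benzofuran and on the 4-hydroxyphenyl group at furan C2; configuration as in 24) | COc1ccc([C@H]2c3c(OC)cc(OC)cc3[C@H]3[C@H](c4ccc(OC)cc4)c4c(OC)cc(OC)cc4[C@@H]4c5c(cc(O)cc5[C@H]23)O[C@H]4c2ccc(O)cc2)cc1 | intermediate
24 | stenophyllol B | Oc1ccc([C@H]2c3c(O)cc(O)cc3[C@H]3[C@H](c4ccc(O)cc4)c4c(O)cc(O)cc4[C@@H]4c5c(cc(O)cc5[C@H]23)O[C@H]4c2ccc(O)cc2)cc1 | target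

Total step count: 14. Longest linear sequence: 12 steps (steps 1, 2, 4, 5, 6, 7, 9, 10, 11, 12, 13, 14); steps 3 and 8 prepare side fragments.

Steps most likely to fail

Step 13. The cation may be captured by C7 of the indane benzo ring (seven-membered closure) or by solvent, the substrate may oligomerize, or the product phenols may be over-oxidized. The fallback uses known chemistry, sets out from 18 and comes back at 24. Bromine–lithium exchange on 18 (n-BuLi, THF, −78 °C) and quenching with DMF should give the benzaldehyde F1. TBAF then frees the resorcinol to give the aldehyde F2. Ortho-selective intramolecular Friedel–Crafts hydroxyalkylation of the phenol by the aldehyde (MgCl2, Et3N, or mild acid) closes the eight-membered ring through the same aryl–carbon bond and gives the cyclic ortho-hydroxybenzhydrol F3. F3 enters the known [4+1] annulation of ortho-hydroxybenzyl alcohols (through their ortho-quinone methides) with the sulfur ylide from (4-methoxybenzyl)dimethylsulfonium tetrafluoroborate and Cs2CO3, which should give the trans-dihydrobenzofuran F4, the analogue of 23 with a methyl ether on the furan C2 aryl group; the facial course of the ylide addition would have to be established. BBr3 then gives 24.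

Step 10. Facial selectivity at the diarylmethine carbon may be poor or reversed, and the C1 configuration may erode through E1 elimination and reprotonation. The fallback sets out from 16 and comes back at 18. Dess–Martin oxidation of 16 gives the aryl ketone F5 (C1 stays trans, being epimerizable). Addition of 4-methoxyphenylmagnesium bromide in the presence of LaCl3·2LiCl gives the tertiary diaryl carbinol F6. Ionic deoxygenation (Et3SiH, TFA, CH2Cl2, −40 °C) then delivers hydride instead of an arene to the diarylmethyl cation, so that the same facial preference yields the opposite configuration at this carbon and thus 18 if arene attack favours the wrong face.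

Step 2. Turnover may be slow on the hindered 1,1-diarylethene, decarbonylation may compete, or enantiocontrol may be insufficient. The fallback sets out from 1 and comes back at 4. MeMgBr addition to 1 gives the carbinol F7, and MnO2 oxidation gives the acetophenone F8. Claisen–Schmidt condensation with 4-methoxybenzaldehyde (KOH, EtOH) gives the 2′-bromochalcone F9. A palladium-catalysed enantioselective reductive Heck cyclization (Pd(OAc)2, the antipode of 3,5-Xyl-MeO-BIPHEP that gives the 3S product, proton sponge, DMF, 80 °C) should then give 4.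

Further compounds
F1 | step 13 | 2-{(R)-[(1R,2S,3S)-2-[3,5-bis(triisopropylsilyloxy)phenyl]-4,6-dimethoxy-3-(4-methoxyphenyl)indan-1-yl](4-methoxyphenyl)methyl}-3,5-dimethoxybenzaldehyde | COc1ccc([C@H]2c3c(OC)cc(OC)cc3[C@@H]([C@H](c3ccc(OC)cc3)c3c(OC)cc(OC)cc3C=O)[C@@H]2c2cc(O[Si](C(C)C)(C(C)C)C(C)C)cc(O[Si](C(C)C)(C(C)C)C(C)C)c2)cc1
F2 | step 13 | 2-{(R)-[(1R,2S,3S)-2-(3,5-dihydroxyphenyl)-4,6-dimethoxy-3-(4-methoxyphenyl)indan-1-yl](4-methoxyphenyl)methyl}-3,5-dimethoxybenzaldehyde | COc1ccc([C@H]2c3c(OC)cc(OC)cc3[C@@H]([C@H](c3ccc(OC)cc3)c3c(OC)cc(OC)cc3C=O)[C@@H]2c2cc(O)cc(O)c2)cc1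
F3 | step 13 | cyclic ortho-hydroxybenzhydrol with the eight-membered ring closed (carbinol centre undefined; other centres as in 23) | COc1ccc([C@H]2c3c(OC)cc(OC)cc3[C@H]3[C@H](c4ccc(OC)cc4)c4c(OC)cc(OC)cc4C(O)c4c(O)cc(O)cc4[C@H]23)cc1
F4 | step 13 | hepta-O-methylstenophyllol B (as 23, with OMe also on the aryl group at furan C2) | COc1ccc([C@H]2c3c(OC)cc(OC)cc3[C@H]3[C@H](c4ccc(OC)cc4)c4c(OC)cc(OC)cc4[C@@H]4c5c(cc(O)cc5[C@H]23)O[C@H]4c2ccc(OC)cc2)cc1
F5 | step 10 | (2-bromo-4,6-dimethoxyphenyl)[(1S,2R,3S)-2-[3,5-bis(triisopropylsilyloxy)phenyl]-4,6-dimethoxy-3-(4-methoxyphenyl)indan-1-yl]methanone | COc1ccc([C@H]2c3c(OC)cc(OC)cc3[C@@H](C(=O)c3c(OC)cc(OC)cc3Br)[C@@H]2c2cc(O[Si](C(C)C)(C(C)C)C(C)C)cc(O[Si](C(C)C)(C(C)C)C(C)C)c2)cc1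
F6 | step 10 | (2-bromo-4,6-dimethoxyphenyl)(4-methoxyphenyl)[(1S,2R,3S)-2-[3,5-bis(triisopropylsilyloxy)phenyl]-4,6-dimethoxy-3-(4-methoxyphenyl)indan-1-yl]methanol (carbinol centre undefined) | COc1ccc([C@H]2c3c(OC)cc(OC)cc3[C@@H](C(O)(c3ccc(OC)cc3)c3c(OC)cc(OC)cc3Br)[C@@H]2c2cc(O[Si](C(C)C)(C(C)C)C(C)C)cc(O[Si](C(C)C)(C(C)C)C(C)C)c2)cc1
F7 | step 2 | 1-(2-bromo-3,5-dimethoxyphenyl)ethanol | COc1cc(OC)c(Br)c(C(C)O)c1
F8 | step 2 | 1-(2-bromo-3,5-dimethoxyphenyl)ethanone | COc1cc(OC)c(Br)c(C(C)=O)c1
F9 | step 2 | (E)-1-(2-bromo-3,5-dimethoxyphenyl)-3-(4-methoxyphenyl)prop-2-en-1-one | COc1ccc(/C=C/C(=O)c2cc(OC)cc(OC)c2Br)cc1
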